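The constants were drawn at random within sensible limits; no experiment stands behind them.

**The balance.** Keep one sum in view: starting material, intermediate, target and side product, as fractions of the charge with the side product counted double, add up to one.

| flask | starting material | time | remark |
|---|---|---|---|
| beta | 1.3 M | 5.0 d | everything together in a closed stirred flask, run for 5.0 d |
| zeta | 1.3 M |  | one stirred flow tank at steady state, fed with the mixture as stated, mean residence time 5.0 d |

    starting material → intermediate (k1 = 0.037 h⁻¹)
    intermediate → target (k2 = 0.094 h⁻¹)
    starting material + target → side product (k3 = 0.057 M⁻¹ h⁻¹)

- percentages count the starting material that a species holds: one side product counts as two
- the stated concentrations are those of everything mixed, before any reaction; amounts are the same in each set-up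
- run time (beta): 5.0 d

- the set-up with the highest share of target in all that became target or side product, at the outlet or at the end ("none" if the first two lie within 2 percentage points) (beta / zeta / none)
- share of target in all that became target or side product, at the outlet or at the end, beta
- share of target in all that became target or side product, at the outlet or at the end, zeta

**Closed flask.** In beta, treat starting material as decaying at one mean constant: the step-one constant divided by the mean of one and the target share. Take target's loss constant at full charge, 0.0741 h⁻¹, times the intermediate's constant, over the mean constant times the sum of the mean constant and the intermediate's constant. Starting from the bare step-one constant, this gives a ratio of 1.44 and a share of 41.0 %. Put each share back: 52.5 %, 49.8 %, 50.4 %. So reckon the side ratio, side product's fraction over target's at the end, at 0.984, and the share as one over one plus that ratio.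

**Flow tank.** In zeta, the ratio is twice the full-charge loss constant times the residence time times the fraction of starting material left. Going round the tank balance, that fraction runs 18.4 %, 12.5 %, 13.2 %. Expect a share of 29.9 %, lower than beta's.

**The forecast.** It says beta, with 49 % (45 % to 53 %) and 30 % (28 % to 32 %), since “the stirred tank holds both at once throughout”.

**The result.** Read 50.1 % for beta and 30.0 % for zeta, so beta leads, and the share reckoned from the side ratio, 50.4 %, stands beside the first. In beta, target is made 3.33 times faster than it is used up at 0.539 d, and its half-life by step 3 alone, with starting material as charged, 0.39 d, is shorter than 5.0 d. For the neighbour of beta charged with 2.2 M, scale the ratio with the charge to 1.66, a share of 37.5 %. One more round gives 40.3 %, and that flask stands at 39.8 %.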